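**Strategy.** The route rests on cutting the C3 methylene out of the chromanone ring. What remains, O1–C2(aryl)–C4(O)–C4a–C8a, is the furan ring of a 2-aryl-3-siloxybenzofuran. Asymmetric Simmons–Smith dearomatisation adds the future C3 as a cyclopropane, giving the precursor, a cis-fused 1a-aryl-6b-siloxycyclopropa[b]benzofuran. In the key step its cyclopropanolate breaks the ring-fusion bond: the five-membered O-heterocycle becomes the six-membered chromanone and C2 receives H with inversion, so (1aR) becomes (2S). The step exploits the β-aryloxy ketone O1–C2–C3–C4=O of the chromanone ring as a masked homoenolate. The cyclohexene follows from an exo-selective, chiral boron-mediated Diels–Alder reaction of the dehydroprenyl diene with a 2'-hydroxychalcone.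

Key step: step 7

Assumption: step 4 is written for the dipeptide enantiomer that gives the drawn configuration of 7, as checked in the first run. (S)-VANOL (step 11) is written as the ligand giving the required enantiomer; the sense of induction on these substrates is not secured by analogy, and the antipodal ligand is taken if the first run shows the opposite sense.

Assumption: protonation in step 7 follows the inversion course known for base-induced cyclopropanol opening, so (1aR,6bR)-11 maps onto (2S)-13; if retention operates, the antipodal dipeptide is used in step 4.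

Step 1
Reactants: 1 6-hydroxy-1-benzofuran-3(2H)-one
Product: 2 6-(methoxymethoxy)-1-benzofuran-3(2H)-one
Conditions: MOMCl (1.2 equiv), i-Pr2NEt (1.5 equiv), CH2Cl2, 0 °C → rt
Reagents that add atoms: chloromethyl methyl ether (MOMCl), COCCl
Why: O-alkylation (MOM protection) of the acidic para-acyl phenol with a hindered amine base, which should leave the enolisable C2 methylene of the coumaranone untouched.

Step 2
Reactants: 3 4,6-dibromobenzene-1,3-diol
Product: 4 1,5-dibromo-2,4-bis(methoxymethoxy)benzene
Conditions: MOMCl (2.5 equiv), i-Pr2NEt (3 equiv), CH2Cl2, 0 °C → rt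
Reagents that add atoms: chloromethyl methyl ether (MOMCl), COCCl
Why: Double MOM protection of the resorcinol gives a C2-symmetric dibromide whose two C–Br bonds are equivalent, so mono-coupling in step 3 needs no regiocontrol.

Step 3
Reactants: 2 6-(methoxymethoxy)-1-benzofuran-3(2H)-one, 4 1,5-dibromo-2,4-bis(methoxymethoxy)benzene
Product: 6 {[2-[5-bromo-2,4-bis(methoxymethoxy)phenyl]-6-(methoxymethoxy)-1-benzofuran-3-yl]oxy}triethylsilane, via sodium benzofuran-3-olate 5 (not isolated)
Conditions: 2, NaOt-Bu (2.2 equiv), THF, 0 °C; then 4 (3 equiv), Pd2(dba)3 (2.5 mol%), P(t-Bu)3 (6 mol%), toluene, 50 °C; then Et3SiCl (2.5 equiv), 0 °C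
Reagents that add atoms: chlorotriethylsilane, CC[Si](Cl)(CC)CC
Why: Palladium-catalysed ketone α-arylation on the fully pre-formed enolate (no free ketone, hence no self-aldol); excess dibromide and deactivation of the second C–Br by the electron-rich enolate ring should enforce mono-coupling, and O-silylation traps the aromatic enolate as the 3-siloxybenzofuran.

Step 4
Reactants: 6 {[2-[5-bromo-2,4-bis(methoxymethoxy)phenyl]-6-(methoxymethoxy)-1-benzofuran-3-yl]oxy}triethylsilane
Product: 7 (1aR,6bR)-1a-[5-bromo-2,4-bis(methoxymethoxy)phenyl]-4-(methoxymethoxy)-6b-(triethylsilyloxy)-1a,6b-dihydro-1H-cyclopropa[b][1]benzofuran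
Conditions: Et2Zn (2 equiv), CH2I2 (4 equiv), N-Boc-valylproline methyl ester (1.25 equiv; D,D or L,L series, whichever gives (1aR,6bR)-7), CH2Cl2, −40 → 0 °C
Reagents that add atoms: diiodomethane, ICI
Why: Simmons–Smith cyclopropanation of a silyl enol ether with a dipeptide-modified zinc carbenoid, here dearomatising the furan C2=C3 bond; cis-fusion is compulsory, so both quaternary centres are set together by the face the chiral carbenoid selects.

Step 5
Reactants: 8 2-methylbut-1-en-3-yne, 9 pinacolborane
Product: 10 4,4,5,5-tetramethyl-2-[(1E)-3-methylbuta-1,3-dien-1-yl]-1,3,2-dioxaborolane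
Conditions: Cp2Zr(H)Cl (5 mol%), Et3N (10 mol%), neat, 60 °C
Reagents that add atoms: none
Why: Zirconocene hydrochloride-catalysed syn, anti-Markovnikov hydroboration of the terminal alkyne, chemoselective over the 1,1-disubstituted alkene, should give the E-dienylboronate.

Step 6
Reactants: 7 (1aR,6bR)-1a-[5-bromo-2,4-bis(methoxymethoxy)phenyl]-4-(methoxymethoxy)-6b-(triethylsilyloxy)-1a,6b-dihydro-1H-cyclopropa[b][1]benzofuran, 10 4,4,5,5-tetramethyl-2-[(1E)-3-methylbuta-1,3-dien-1-yl]-1,3,2-dioxaborolane
Product: 11 (1aR,6bR)-1a-[2,4-bis(methoxymethoxy)-5-[(1E)-3-methylbuta-1,3-dien-1-yl]phenyl]-4-(methoxymethoxy)-6b-(triethylsilyloxy)-1a,6b-dihydro-1H-cyclopropa[b][1]benzofuran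
Conditions: 10 (1.5 equiv), Pd(OAc)2 (5 mol%), SPhos (10 mol%), K3PO4 (3 equiv), THF/H2O (10:1), 40 °C
Reagents that add atoms: none
Why: Suzuki–Miyaura coupling with retention of the E geometry, placed before the ring enlargement so that the base meets the non-enolisable silyl-protected cyclopropane and not the base-labile flavanone.

Step 7
Reactants: 11 (1aR,6bR)-1a-[2,4-bis(methoxymethoxy)-5-[(1E)-3-methylbuta-1,3-dien-1-yl]phenyl]-4-(methoxymethoxy)-6b-(triethylsilyloxy)-1a,6b-dihydro-1H-cyclopropa[b][1]benzofuran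
Product: 13 (2S)-2-[2,4-bis(methoxymethoxy)-5-[(1E)-3-methylbuta-1,3-dien-1-yl]phenyl]-7-(methoxymethoxy)-2,3-dihydro-4H-chromen-4-one, via tetrabutylammonium cyclopropanolate 12 (not isolated)
Conditions: Bu4NF (1.05 equiv), MeOH (10 equiv), THF, −78 → −30 °C; then AcOH (1.5 equiv), −30 °C
Reagents that add atoms: none
Why: Proposed new method: fluoride removes the triethylsilyl group and the liberated cyclopropanolate 12 collapses to the aryl ketone with heterolysis of the ring-fusion bond C1a–C6b, the carbon that becomes C2 taking a proton from methanol in an SE2 process. The closest known reaction is the base-induced homoketonisation of 2-arylcyclopropanols, which cleaves toward the benzylic carbon and protonates it with inversion; its use to enlarge a furan-fused siloxycyclopropane has not been shown. No cyclisation takes place: the six-membered ring O1–C2–C3–C4–C4a–C8a appears when the zero-atom bridge of the 2-oxabicyclo[3.1.0]hexane core is cut, so that the cyclopropane methylene becomes C3 inside the former five-membered ring. The C2 stereocentre is controlled by the configuration of C1a: protonation anti to the departing carbonyl carbon turns (1aR) into (2S), the front face being screened by the still-tethered C4. The step needs cleavage of the internal and not the external cyclopropane bond, which the aryl and aryloxy groups on C1a (carbanion stabilisation) and the higher strain of the fusion bond should secure. It also needs the product to escape base-induced retro-oxa-Michael opening, hence the low temperature, the excess methanol and the acetic acid quench.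

Step 8
Reactants: 14 1-(2,4-dihydroxyphenyl)ethanone
Product: 15 1-[2-hydroxy-4-(methoxymethoxy)phenyl]ethanone
Conditions: MOMCl (1.1 equiv), K2CO3 (1.5 equiv), acetone, 0 °C → rt
Reagents that add atoms: chloromethyl methyl ether (MOMCl), COCCl
Why: Selective O-alkylation of the 4-OH, because the 2-OH is held in a hydrogen bond to the carbonyl and stays free for boron chelation in step 11.

Step 9
Reactants: 16 2,4-dihydroxybenzaldehyde
Product: 17 2,4-bis(methoxymethoxy)benzaldehyde
Conditions: MOMCl (3 equiv), K2CO3 (4 equiv), acetone, reflux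
Reagents that add atoms: chloromethyl methyl ether (MOMCl), COCCl
Why: Exhaustive MOM protection; excess reagent and heat should also alkylate the chelated 2-OH.

Step 10
Reactants: 15 1-[2-hydroxy-4-(methoxymethoxy)phenyl]ethanone, 17 2,4-bis(methoxymethoxy)benzaldehyde
Product: 18 (2E)-3-[2,4-bis(methoxymethoxy)phenyl]-1-[2-hydroxy-4-(methoxymethoxy)phenyl]prop-2-en-1-one
Conditions: KOH (50% aq), EtOH, rt; then dilute HCl to pH 5
Reagents that add atoms: none
Why: Claisen–Schmidt aldol condensation, in which E1cB dehydration should give the E-enone and the 2'-phenoxide disfavours premature oxa-Michael closure at room temperature.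

Step 11
Reactants: 13 (2S)-2-[2,4-bis(methoxymethoxy)-5-[(1E)-3-methylbuta-1,3-dien-1-yl]phenyl]-7-(methoxymethoxy)-2,3-dihydro-4H-chromen-4-one, 18 (2E)-3-[2,4-bis(methoxymethoxy)phenyl]-1-[2-hydroxy-4-(methoxymethoxy)phenyl]prop-2-en-1-one
Product: 19 hexakis-O-methoxymethyl guangsangon N: the (2S)-7-(methoxymethoxy)flavanone whose 2',4'-bis(methoxymethoxy)phenyl ring carries at C5' the all-trans (3''R,4''R,5''S)-5''-[2,4-bis(methoxymethoxy)phenyl]-4''-[2-hydroxy-4-(methoxymethoxy)benzoyl]-1''-methylcyclohex-1''-en-3''-yl group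
Conditions: (S)-VANOL (1.2 equiv), BH3·THF (1.2 equiv), AcOH (1.2 equiv), THF, rt, then evaporation; 18 (1.0 equiv), 13 (1.3 equiv), 4 Å MS, PhCF3, rt
Reagents that add atoms: none
Why: Diels–Alder cycloaddition in which the 2'-hydroxy ketone is bound as a six-membered chelate to the VANOL borate, lowering the enone LUMO and screening one face; the unsubstituted diene terminus bonds to the β-carbon (C6''–C5''), the E-enone fixes C4''/C5'' trans, exo approach of the aroyl group should give C3''/C4'' trans, and the ligand sets the absolute sense (3''R,4''R,5''S), the remote (2S) centre playing no part.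

Step 12
Reactants: 19 hexakis-O-methoxymethyl guangsangon N
Product: 20 guangsangon N
Conditions: HCl (3 M aq)/MeOH/THF (1:4:2), 40 °C
Reagents that add atoms: none
Why: Acid-catalysed transacetalisation of the six aryl MOM ethers to methanol, mild enough that the flavanone C2–O bond, the α-keto centre C4'' and the trisubstituted alkene should survive; no stereocentre is formed or touched.

**Compound list**

1 | 6-hydroxy-1-benzofuran-3(2H)-one | O=C1COc2cc(O)ccc21 | starting material
2 | 6-(methoxymethoxy)-1-benzofuran-3(2H)-one | O=C1COc2cc(OCOC)ccc21 | intermediate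
3 | 4,6-dibromobenzene-1,3-diol | Oc1cc(O)c(Br)cc1Br | starting material
4 | 1,5-dibromo-2,4-bis(methoxymethoxy)benzene | COCOc1cc(OCOC)c(Br)cc1Br | intermediate
5 | sodium 2-[5-bromo-2,4-bis(methoxymethoxy)phenyl]-6-(methoxymethoxy)-1-benzofuran-3-olate | [Na+].[O-]c1c(-c2cc(Br)c(OCOC)cc2OCOC)oc2cc(OCOC)ccc12 | intermediate
6 | {[2-[5-bromo-2,4-bis(methoxymethoxy)phenyl]-6-(methoxymethoxy)-1-benzofuran-3-yl]oxy}triethylsilane | CC[Si](CC)(CC)Oc1c(-c2cc(Br)c(OCOC)cc2OCOC)oc2cc(OCOC)ccc12 | intermediate
7 | (1aR,6bR)-1a-[5-bromo-2,4-bis(methoxymethoxy)phenyl]-4-(methoxymethoxy)-6b-(triethylsilyloxy)-1a,6b-dihydro-1H-cyclopropa[b][1]benzofuran | CC[Si](CC)(CC)O[C@@]12C[C@]1(c1cc(Br)c(OCOC)cc1OCOC)Oc1cc(OCOC)ccc12 | intermediate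
8 | 2-methylbut-1-en-3-yne | CC(=C)C#C | starting material
9 | pinacolborane (4,4,5,5-tetramethyl-1,3,2-dioxaborolane) | CC1(C)OBOC1(C)C | starting material
10 | 4,4,5,5-tetramethyl-2-[(1E)-3-methylbuta-1,3-dien-1-yl]-1,3,2-dioxaborolane | CC(=C)/C=C/B1OC(C)(C)C(C)(C)O1 | intermediate
11 | (1aR,6bR)-1a-[2,4-bis(methoxymethoxy)-5-[(1E)-3-methylbuta-1,3-dien-1-yl]phenyl]-4-(methoxymethoxy)-6b-(triethylsilyloxy)-1a,6b-dihydro-1H-cyclopropa[b][1]benzofuran | CC[Si](CC)(CC)O[C@@]12C[C@]1(c1cc(/C=C/C(C)=C)c(OCOC)cc1OCOC)Oc1cc(OCOC)ccc12 | intermediate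
12 | tetrabutylammonium (1aR,6bR)-1a-[2,4-bis(methoxymethoxy)-5-[(1E)-3-methylbuta-1,3-dien-1-yl]phenyl]-4-(methoxymethoxy)-1a,6b-dihydro-1H-cyclopropa[b][1]benzofuran-6b-olate | CCCC[N+](CCCC)(CCCC)CCCC.[O-][C@@]12C[C@]1(c1cc(/C=C/C(C)=C)c(OCOC)cc1OCOC)Oc1cc(OCOC)ccc12 | intermediate
13 | (2S)-2-[2,4-bis(methoxymethoxy)-5-[(1E)-3-methylbuta-1,3-dien-1-yl]phenyl]-7-(methoxymethoxy)-2,3-dihydro-4H-chromen-4-one | C=C(C)/C=C/c1cc([C@@H]2CC(=O)c3ccc(OCOC)cc3O2)c(OCOC)cc1OCOC | intermediate
14 | 1-(2,4-dihydroxyphenyl)ethanone | CC(=O)c1ccc(O)cc1O | starting material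
15 | 1-[2-hydroxy-4-(methoxymethoxy)phenyl]ethanone | CC(=O)c1ccc(OCOC)cc1O | intermediate
16 | 2,4-dihydroxybenzaldehyde | O=Cc1ccc(O)cc1O | starting material
17 | 2,4-bis(methoxymethoxy)benzaldehyde | COCOc1ccc(C=O)c(OCOC)c1 | intermediate
18 | (2E)-3-[2,4-bis(methoxymethoxy)phenyl]-1-[2-hydroxy-4-(methoxymethoxy)phenyl]prop-2-en-1-one | COCOc1ccc(C(=O)/C=C/c2ccc(OCOC)cc2OCOC)c(O)c1 | intermediate
19 | hexakis-O-methoxymethyl guangsangon N, (2S,3''R,4''R,5''S), free OH ortho to the benzoyl carbonyl | CC1=C[C@@H](c2cc([C@@H]3CC(=O)c4ccc(OCOC)cc4O3)c(OCOC)cc2OCOC)[C@H](C(=O)c2ccc(OCOC)cc2O)[C@@H](c2ccc(OCOC)cc2OCOC)C1 | intermediate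
20 | guangsangon N | CC1=C[C@@H](c2cc([C@@H]3CC(=O)c4ccc(O)cc4O3)c(O)cc2O)[C@H](C(=O)c2ccc(O)cc2O)[C@@H](c2ccc(O)cc2O)C1 | target

**Step count.** Total: 12 steps. Longest linear sequence: 7 steps (steps 1, 3, 4, 6, 7, 11, 12).

**Steps most likely to fail**

1. Step 7 (proposed new method). The cyclopropanolate may open at the external bond instead, giving a 2-methylbenzofuranone with no ring enlargement. Protonation may also lose stereospecificity through a free benzylic carbanion, or the product may racemise by base-induced retro-oxa-Michael opening. The fallback uses known chemistry and keeps the five-to-six ring enlargement. It sets out from 7. Anhydrous FeCl3 in DMF at 0 °C cuts the same ring-fusion bond by one-electron oxidation, a known ring enlargement of bicyclic siloxycyclopropanes, and should give 2-[5-bromo-2,4-bis(methoxymethoxy)phenyl]-2-chloro-7-(methoxymethoxy)chroman-4-one F1. NaOAc in MeOH removes HCl to give the flavone 2-[5-bromo-2,4-bis(methoxymethoxy)phenyl]-7-(methoxymethoxy)-4H-chromen-4-one F2. Asymmetric hydrogenation of the flavone C2=C3 bond (Ru(cod)(2-methylallyl)2, chiral imidazolinylidene ligand of the SINpEt type, KOt-Bu, H2) should give the cis-flavanol (2S,4S)-2-[5-bromo-2,4-bis(methoxymethoxy)phenyl]-7-(methoxymethoxy)chroman-4-ol F3. Dess–Martin periodinane oxidises it to (2S)-2-[5-bromo-2,4-bis(methoxymethoxy)phenyl]-7-(methoxymethoxy)chroman-4-one F4. Suzuki–Miyaura coupling with 10 under weak base (Pd(OAc)2, SPhos, KF, THF/H2O, rt) comes back to the route at 13.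

2. Step 4. Face selection by the chiral zinc carbenoid may be poor on a tetrasubstituted, aryl-flanked enol ether inside a benzofuran. The fallback replaces asymmetric induction by resolution. It sets out from 6: achiral cyclopropanation (Et2Zn, CH2I2, CF3CO2H, CH2Cl2, 0 °C) should give 7 together with its enantiomer (1aS,6bS)-1a-[5-bromo-2,4-bis(methoxymethoxy)phenyl]-4-(methoxymethoxy)-6b-(triethylsilyloxy)-1a,6b-dihydro-1H-cyclopropa[b][1]benzofuran F5. Preparative HPLC on a cellulose tris(3,5-dimethylphenylcarbamate) phase separates the two, and the route is rejoined at 7.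

3. Step 11. The cycloaddition may proceed with insufficient exo preference or insufficient facial selectivity, so that the all-trans (3''R,4''R,5''S) adduct is not the main product. The fallback gives up catalyst control and relies on separation. It sets out from 13 and 18: silica-supported silver nanoparticles (zerovalent silver), CH2Cl2, 50 °C, a known promoter for 2'-hydroxychalcone cycloadditions, should give 19 with three diastereomers. These are the other exo adduct, (2S,3''S,4''S,5''R)-hexakis-O-methoxymethyl diastereomer of 19 F6, and the two endo adducts, (2S,3''S,4''R,5''S)-hexakis-O-methoxymethyl diastereomer of 19 F7 and (2S,3''R,4''S,5''R)-hexakis-O-methoxymethyl diastereomer of 19 F8. Preparative HPLC on a chiral stationary phase isolates 19, where the route is rejoined.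

Further compounds
F1 | step 7 | 2-[5-bromo-2,4-bis(methoxymethoxy)phenyl]-2-chloro-7-(methoxymethoxy)chroman-4-one | O=C1CC(Cl)(c2cc(Br)c(OCOC)cc2OCOC)Oc2cc(OCOC)ccc12
F2 | step 7 | 2-[5-bromo-2,4-bis(methoxymethoxy)phenyl]-7-(methoxymethoxy)-4H-chromen-4-one | O=c1cc(-c2cc(Br)c(OCOC)cc2OCOC)oc2cc(OCOC)ccc12
F3 | step 7 | (2S,4S)-2-[5-bromo-2,4-bis(methoxymethoxy)phenyl]-7-(methoxymethoxy)chroman-4-ol | O[C@H]1C[C@@H](c2cc(Br)c(OCOC)cc2OCOC)Oc2cc(OCOC)ccc12
F4 | step 7 | (2S)-2-[5-bromo-2,4-bis(methoxymethoxy)phenyl]-7-(methoxymethoxy)chroman-4-one | O=C1C[C@@H](c2cc(Br)c(OCOC)cc2OCOC)Oc2cc(OCOC)ccc12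
F5 | step 4 | (1aS,6bS)-1a-[5-bromo-2,4-bis(methoxymethoxy)phenyl]-4-(methoxymethoxy)-6b-(triethylsilyloxy)-1a,6b-dihydro-1H-cyclopropa[b][1]benzofuran | CC[Si](CC)(CC)O[C@]12C[C@@]1(c1cc(Br)c(OCOC)cc1OCOC)Oc1cc(OCOC)ccc12
F6 | step 11 | (2S,3''S,4''S,5''R)-hexakis-O-methoxymethyl diastereomer of 19 (exo) | CC1=C[C@H](c2cc([C@@H]3CC(=O)c4ccc(OCOC)cc4O3)c(OCOC)cc2OCOC)[C@@H](C(=O)c2ccc(OCOC)cc2O)[C@H](c2ccc(OCOC)cc2OCOC)C1
F7 | step 11 | (2S,3''S,4''R,5''S)-hexakis-O-methoxymethyl diastereomer of 19 (endo) | CC1=C[C@H](c2cc([C@@H]3CC(=O)c4ccc(OCOC)cc4O3)c(OCOC)cc2OCOC)[C@H](C(=O)c2ccc(OCOC)cc2O)[C@@H](c2ccc(OCOC)cc2OCOC)C1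
F8 | step 11 | (2S,3''R,4''S,5''R)-hexakis-O-methoxymethyl diastereomer of 19 (endo) | CC1=C[C@@H](c2cc([C@@H]3CC(=O)c4ccc(OCOC)cc4O3)c(OCOC)cc2OCOC)[C@@H](C(=O)c2ccc(OCOC)cc2O)[C@H](c2ccc(OCOC)cc2OCOC)C1
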